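**Strategy.** Drimane numbering is used (C1–C10 decalin, C11 = CH2OAr on C9). Ring A is a cyclohexane whose C4–C5 unit sits α,β to the C6 ketone of ring B. The route therefore treats C4=C5–C6=O as an enone dienophile and C10=C1–C2=C3 as a diene. An acyclic (Z)-dienone triene aryl ether, with C9 as its only stereocentre and the coumarin already in place, should undergo a Lewis acid-promoted intramolecular Diels–Alder reaction. This forms C5–C10 and C3–C4, closes rings A and B at once and sets C10 and C5. Enolate reprotonation at C5, allylic hydroxylation at C3 and alkene hydrogenation finish the synthesis.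

Key step: step 10

Remark: in the target H5 is trans, C11 is cis and the 3-hydroxyl is trans (axial) to the C10 methyl; epoxide 5 is not assumed to be commercial and is made in steps 1 and 2.

Step 1
Reactants: 1 2-chloro-N-methoxy-N-methylacetamide; 2 isopropenylmagnesium bromide
Product: 3 1-chloro-3-methylbut-3-en-2-one
Conditions: THF, −78 to 0 °C; cold 1 M HCl quench
Reagents that add atoms: none
Why: Weinreb ketone synthesis; the chelated tetrahedral magnesium adduct survives until the acidic quench, so the Grignard reagent adds only once.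

Step 2
Reactants: 3 1-chloro-3-methylbut-3-en-2-one
Product: 5 (R)-2-(prop-1-en-2-yl)oxirane, via chlorohydrin 4 (not isolated)
Conditions: (R)-2-methyl-CBS-oxazaborolidine (10 mol %), catecholborane, toluene, −78 °C; then 2 M NaOH, Et2O, 0 °C to rt
Reagents that add atoms: none
Why: CBS reduction, with the isopropenyl group acting as the large substituent, should set the R carbinol; intramolecular Williamson closure then gives the epoxide without touching that centre.

Step 3
Reactants: 5 (R)-2-(prop-1-en-2-yl)oxirane; 6 ethynyltrimethylsilane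
Product: 8 (R)-2-(prop-1-en-2-yl)but-3-yn-1-ol, via silylalkynol 7 (not isolated)
Conditions: 6, n-BuLi, toluene, −40 °C; Et2AlCl, 0 °C; then 5, 0 °C; work-up; K2CO3, MeOH, rt
Reagents that add atoms: none
Why: The alkynylalane activates the vinyl oxirane and transfers the alkynyl group to the allylic carbon in an SN2 opening with inversion, which sets C9; methanolysis then removes the silyl group.

Step 4
Reactants: 8 (R)-2-(prop-1-en-2-yl)but-3-yn-1-ol
Product: 10 (R,E)-4-iodo-3-methyl-2-(prop-1-en-2-yl)but-3-en-1-ol, via alkenylalane 9 (not isolated)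
Conditions: AlMe3 (3 equiv), Cp2ZrCl2 (0.3 equiv), CH2Cl2, 0 °C to rt; then I2, THF, −30 °C
Reagents that add atoms: trimethylaluminium, C[Al](C)C; iodine, II
Why: Negishi carboalumination adds methyl (to the internal carbon, the future C10) and aluminium syn across the terminal alkyne; iodinolysis with retention gives the E iodide, and the 1,1-disubstituted alkene is inert.

Step 5
Reactants: 10 (R,E)-4-iodo-3-methyl-2-(prop-1-en-2-yl)but-3-en-1-ol; 11 acryloyl chloride
Product: 12 (R,E)-4-iodo-3-methyl-2-(prop-1-en-2-yl)but-3-en-1-yl acrylate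
Conditions: Et3N, DMAP (cat.), CH2Cl2, −78 to 0 °C
Reagents that add atoms: none
Why: Standard O-acylation of a primary alcohol.

Step 6
Reactants: 12 (R,E)-4-iodo-3-methyl-2-(prop-1-en-2-yl)but-3-en-1-yl acrylate
Product: 13 (R)-5-[(E)-1-iodoprop-1-en-2-yl]-4-methyl-5,6-dihydro-2H-pyran-2-one
Conditions: second-generation Grubbs catalyst, RuCl2(=CHPh)(PCy3)(H2IMes) (5 mol %), toluene, 80 °C
Reagents that add atoms: none
Why: Ring-closing metathesis between the acrylate and the isopropenyl group closes the six-membered lactone and so locks the trisubstituted C7=C8 bond in the Z geometry; the iodoalkene does not engage the ruthenium carbene.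

Step 7
Reactants: 13 (R)-5-[(E)-1-iodoprop-1-en-2-yl]-4-methyl-5,6-dihydro-2H-pyran-2-one; 14 tributyl(vinyl)stannane
Product: 15 (S)-4-methyl-5-[(E)-penta-2,4-dien-2-yl]-5,6-dihydro-2H-pyran-2-one
Conditions: Pd(PPh3)4 (5 mol %), CuI (10 mol %), DMF, 40 °C
Reagents that add atoms: none
Why: Stille coupling proceeds with retention of the E geometry under neutral conditions, so the acidic γ-hydrogen at C9 is not exposed to base (the descriptor changes only through CIP priorities).

Step 8
Reactants: 15 (S)-4-methyl-5-[(E)-penta-2,4-dien-2-yl]-5,6-dihydro-2H-pyran-2-one; 16 1-bromo-2-methylprop-1-ene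
Product: 18 (5Z,7S,8E)-7-(hydroxymethyl)-2,6,8-trimethylundeca-2,5,8,10-tetraen-4-one, via lithium hemiketal alkoxide 17 (not isolated)
Conditions: 16, t-BuLi (2 equiv), Et2O, −78 °C; then 15, THF, −78 °C; AcOH, −78 °C
Reagents that add atoms: none
Why: 1,2-Addition of the alkenyllithium to the lactone should stop at the tetrahedral lithium hemiketal at −78 °C; protonation releases the Z dienone (C4=C5–C6=O now present) and the free C11 hydroxyl.

Step 9
Reactants: 18 (5Z,7S,8E)-7-(hydroxymethyl)-2,6,8-trimethylundeca-2,5,8,10-tetraen-4-one; 19 umbelliferone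
Product: 20 7-{[(2S,3Z)-3,7-dimethyl-5-oxo-2-[(E)-penta-2,4-dien-2-yl]octa-3,6-dien-1-yl]oxy}-2H-chromen-2-one
Conditions: PPh3, DIAD, THF, 0 °C to rt
Reagents that add atoms: none
Why: Mitsunobu etherification of the unhindered primary alcohol (reacting through its open-chain form) with the acidic phenol; C9 is not involved.

Step 10
Reactants: 20 7-{[(2S,3Z)-3,7-dimethyl-5-oxo-2-[(E)-penta-2,4-dien-2-yl]octa-3,6-dien-1-yl]oxy}-2H-chromen-2-one
Product: 21 5-epi-3-deoxy-1,2-didehydroferocaulidin (cis-fused; H5, C10 methyl and C11 on one face)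
Conditions: Me2AlCl (2.5 equiv), CH2Cl2, −78 to −20 °C
Reagents that add atoms: none
Why: The closest known reaction type is the Lewis acid-promoted intramolecular Diels–Alder reaction of 1,7,9-decatrien-3-ones (type 1, carbonyl inside the tether): Me2AlCl on the C6 carbonyl activates C4=C5, and in a concerted, asynchronous [4+2] transition state the unsubstituted diene terminus C3 bonds to the electrophilic β-carbon C4 while C10 bonds to C5. Ring B closes through the planar four-atom tether C9–C8=C7–C6 (six-membered, fused mode), and ring A is the cycloaddition ring itself. For C5 and C10, the endo mode (C6 carbonyl under the diene), which the Lewis acid favours, should give the cis ring fusion. For C10 relative to C9, the C11 arm should take the pseudo-axial site on the forming cyclohexenone ring to avoid A(1,2) strain with the C8 methyl, which places C11 cis to the C10 methyl; the E geometry of C10=C1 keeps that methyl inside. The step needs endo over exo selectivity and one diene face; regiochemistry and the choice of C4=C5 over C7=C8 are fixed by the tether, and Nazarov closure is disfavoured because it would join two fully substituted carbons (C4 and C8).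

Step 11
Reactants: 21 5-epi-3-deoxy-1,2-didehydroferocaulidin
Product: 23 3-deoxy-1,2-didehydroferocaulidin (trans-fused), via lithium enolate 22 (not isolated)
Conditions: LDA (1.1 equiv), THF, −78 °C; then AcOH, −78 °C to rt
Reagents that add atoms: none
Why: Kinetic deprotonation at the only α′ position (C5) gives the cross-conjugated enolate, which cannot expel the aryloxy group; protonation on the face opposite the pseudo-axial C10 methyl and the C11 arm should give the trans ring fusion, which is also expected to be the more stable one.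

Step 12
Reactants: 23 3-deoxy-1,2-didehydroferocaulidin
Product: 24 1,2-didehydroferocaulidin (axial 3-hydroxyl, trans to the C10 methyl)
Conditions: SeO2 (0.5 equiv), t-BuOOH (2 equiv), salicylic acid (cat.), CH2Cl2, rt
Reagents that add atoms: selenium dioxide, O=[Se]=O; tert-butyl hydroperoxide (terminal oxidant), CC(C)(C)OO
Why: Selenium dioxide allylic hydroxylation (ene reaction, then [2,3]-sigmatropic shift): C3 carries the only allylic hydrogens of C1=C2, and selenium should attack C1 and deliver oxygen to C3 on the face opposite the axial C10 methyl, giving the axial alcohol; the enone and coumarin double bonds are too electron-poor to compete.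

Step 13
Reactants: 24 1,2-didehydroferocaulidin
Product: 25 ferocaulidin
Conditions: H2 (1 atm), [Ir(cod)(PCy3)(py)]PF6 (5 mol %), CH2Cl2, 0 °C to rt
Reagents that add atoms: none
Why: Hydroxyl-directed hydrogenation with the cationic iridium catalyst should reduce the allylic-alcohol C1=C2 bond in preference to the trisubstituted enone and the coumarin double bonds; no stereocentre is formed.

**Compound list**

1 | 2-chloro-N-methoxy-N-methylacetamide | ClCC(=O)N(C)OC | starting material
2 | isopropenylmagnesium bromide | CC(=C)[Mg]Br | starting material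
3 | 1-chloro-3-methylbut-3-en-2-one | CC(=C)C(=O)CCl | intermediate
4 | (R)-1-chloro-3-methylbut-3-en-2-ol (chlorohydrin) | ClC[C@H](O)C(C)=C | intermediate
5 | (R)-2-(prop-1-en-2-yl)oxirane | CC(=C)[C@@H]1CO1 | intermediate
6 | ethynyltrimethylsilane | C#C[Si](C)(C)C | starting material
7 | (R)-2-(prop-1-en-2-yl)-4-(trimethylsilyl)but-3-yn-1-ol (silylalkynol) | C[Si](C)(C)C#C[C@@H](C(C)=C)CO | intermediate
8 | (R)-2-(prop-1-en-2-yl)but-3-yn-1-ol | C#C[C@@H](C(C)=C)CO | intermediate
9 | (E)-alkenyldimethylalane, as its dimethylaluminium alkoxide | C[Al](C)/C=C(\C)[C@@H](C(C)=C)CO[Al](C)C | intermediate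
10 | (R,E)-4-iodo-3-methyl-2-(prop-1-en-2-yl)but-3-en-1-ol | I/C=C(\C)[C@@H](C(C)=C)CO | intermediate
11 | acryloyl chloride | C=CC(=O)Cl | starting material
12 | (R,E)-4-iodo-3-methyl-2-(prop-1-en-2-yl)but-3-en-1-yl acrylate | I/C=C(\C)[C@@H](C(C)=C)COC(=O)C=C | intermediate
13 | (R)-5-[(E)-1-iodoprop-1-en-2-yl]-4-methyl-5,6-dihydro-2H-pyran-2-one | O=C1C=C(C)[C@H](/C(C)=C/I)CO1 | intermediate
14 | tributyl(vinyl)stannane | C=C[Sn](CCCC)(CCCC)CCCC | starting material
15 | (S)-4-methyl-5-[(E)-penta-2,4-dien-2-yl]-5,6-dihydro-2H-pyran-2-one | O=C1C=C(C)[C@H](/C(C)=C/C=C)CO1 | intermediate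
16 | 1-bromo-2-methylprop-1-ene | CC(C)=CBr | starting material
17 | lithium hemiketal alkoxide from addition to 15 | [Li+].[O-]C1(C=C(C)C)C=C(C)[C@H](/C(C)=C/C=C)CO1 | intermediate
18 | (5Z,7S,8E)-7-(hydroxymethyl)-2,6,8-trimethylundeca-2,5,8,10-tetraen-4-one | CC(C)=CC(=O)/C=C(C)\[C@@H](CO)/C(C)=C/C=C | intermediate
19 | umbelliferone (7-hydroxy-2H-chromen-2-one) | Oc1ccc2ccc(=O)oc2c1 | starting material
20 | 7-{[(2S,3Z)-3,7-dimethyl-5-oxo-2-[(E)-penta-2,4-dien-2-yl]octa-3,6-dien-1-yl]oxy}-2H-chromen-2-one | CC(C)=CC(=O)/C=C(C)\[C@@H](COc1ccc2ccc(=O)oc2c1)/C(C)=C/C=C | intermediate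
21 | 5-epi-3-deoxy-1,2-didehydroferocaulidin (cis-fused cycloadduct) | CC1=CC(=O)[C@H]2C(C)(C)CC=C[C@@]2(C)[C@@H]1COc1ccc2ccc(=O)oc2c1 | intermediate
22 | lithium enolate (C5=C6–OLi) of 21 | [Li+].CC1=CC([O-])=C2C(C)(C)CC=C[C@@]2(C)[C@@H]1COc1ccc2ccc(=O)oc2c1 | intermediate
23 | 3-deoxy-1,2-didehydroferocaulidin (trans-fused) | CC1=CC(=O)[C@@H]2C(C)(C)CC=C[C@@]2(C)[C@@H]1COc1ccc2ccc(=O)oc2c1 | intermediate
24 | 1,2-didehydroferocaulidin | CC1=CC(=O)[C@@H]2C(C)(C)[C@@H](O)C=C[C@@]2(C)[C@@H]1COc1ccc2ccc(=O)oc2c1 | intermediate
25 | ferocaulidin | CC1=CC(=O)[C@@H]2C(C)(C)[C@@H](O)CC[C@@]2(C)[C@@H]1COc1ccc2ccc(=O)oc2c1 | target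

**Step count and risks**

Total step count: 13. Longest linear sequence: 13 steps (1 to 25); 6, 11, 14, 16 and 19 enter as commercial partners.

Steps most likely to fail:

1. Step 10 (key cycloaddition). The Lewis acid may be diverted by the coumarin carbonyl, or may ionise the aryloxymethyl group, before the slow cycloaddition at the β,β-dimethyl terminus takes place. More forcing conditions would then erode the endo preference and the facial preference. The fallback cyclises before arylation. Setting out from 18, silylation (TBDPSCl, imidazole, DMF) gives the silyl ether F1, which has neither a Lewis-basic lactone nor an ionisable aryloxy group. MeAlCl2 (CH2Cl2, −78 to −40 °C) should then give the cis-fused silyl ether F2. LDA followed by AcOH (as in step 11) gives the trans-fused silyl ether F3, and HF·pyridine (THF, 0 °C) gives the primary alcohol F4. Mitsunobu reaction of F4 with 19 (PPh3, DIAD, THF) comes back to the route at 23.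

2. Step 12 (allylic hydroxylation). Over-oxidation to the enone, competing attack on the allylic positions of ring B, or oxygen delivery to the wrong face of C3 may occur. The fallback oxidises fully and reduces back. Setting out from 23, CrO3·3,5-dimethylpyrazole (CH2Cl2, −20 °C) gives the Δ1-3-ketone F5. [(Ph3P)CuH]6 (benzene, rt) reduces only the less substituted ring A enone conjugatively to the 3-ketone F6. K[(s-Bu)3BH] (THF, −78 °C) then attacks C3 from the equatorial direction and should give the axial alcohol, which is the target 25.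

3. Step 8 (single addition to the lactone). A second addition of the alkenyllithium to the released ketone, or γ-deprotonation of the lactone at C9 with erosion of the stereocentre, may occur. The fallback uses an acyl equivalent that cannot over-add. Setting out from 15, aminolysis with MeNHOMe·HCl and AlMe3 (CH2Cl2, 0 °C) gives the (Z)-hydroxy Weinreb amide F7. 2-Methylprop-1-enylmagnesium bromide (3 equiv, THF, −20 °C) then adds once to the chelated amide and comes back to the route at 18.

Further compounds
F1 | step 10 | tert-butyldiphenylsilyl ether of 18 | CC(C)=CC(=O)/C=C(C)\[C@@H](CO[Si](c1ccccc1)(c1ccccc1)C(C)(C)C)/C(C)=C/C=C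
F2 | step 10 | cis-fused cycloadduct silyl ether | CC1=CC(=O)[C@H]2C(C)(C)CC=C[C@@]2(C)[C@@H]1CO[Si](c1ccccc1)(c1ccccc1)C(C)(C)C
F3 | step 10 | trans-fused silyl ether | CC1=CC(=O)[C@@H]2C(C)(C)CC=C[C@@]2(C)[C@@H]1CO[Si](c1ccccc1)(c1ccccc1)C(C)(C)C
F4 | step 10 | trans-fused primary alcohol (free C11 hydroxyl) | CC1=CC(=O)[C@@H]2C(C)(C)CC=C[C@@]2(C)[C@@H]1CO
F5 | step 12 | Δ1-3-ketone (3-oxo analogue of 23) | CC1=CC(=O)[C@@H]2C(C)(C)C(=O)C=C[C@@]2(C)[C@@H]1COc1ccc2ccc(=O)oc2c1
F6 | step 12 | 3-ketone (3-dehydroferocaulidin) | CC1=CC(=O)[C@@H]2C(C)(C)C(=O)CC[C@@]2(C)[C@@H]1COc1ccc2ccc(=O)oc2c1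
F7 | step 8 | (Z)-hydroxy Weinreb amide from 15 | CON(C)C(=O)/C=C(C)\[C@@H](CO)/C(C)=C/C=C
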